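A small charge of initiator starts the chains in both flasks, and it turns into living ends that go on taking up free monomer.

    free monomer + initiator → living end + monomer in chains (k1 = 2.75 /M/s, Ea1 = 50.0 kJ/mol)
    free monomer + living end → monomer in chains + living end, rate k2*[living end]*[free monomer] (k2 = 142 /M/s, Ea2 = 42.0 kJ/mol)
    monomer in chains + initiator ⇌ isomer of the product + initiator, rate k3*[initiator]*[monomer in chains] forward; the back reaction follows from the equilibrium constant (K3 = 0.36, k3 = 308 /M/s, Ea3 = 53.0 kJ/mol, ΔH3 = −23.0 kJ/mol)
    (constants at 50 °C)

- birch: free monomer 0.086 M; initiator 0.2 mol%; temperature 65 °C; time 20 s
- elm: free monomer 0.086 M; initiator 0.2 mol%; temperature 50 °C; time 20 s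

- at 50 °C the constants are as listed, elsewhere as the activation energies and enthalpies make them

1. which of these there is most of at the end, counted by the free monomer in it, birch (isomer of the product / free monomer / monomer in chains)
2. which of these there is most of at the end, counted by the free monomer in it, elm (isomer of the product / free monomer / monomer in chains)
3. the largest of these amounts at the end, in percent of the free monomer charged, birch
4. the largest of these amounts at the end, in percent of the free monomer charged, elm

The charge of initiator is 1.72 × 10⁻⁴ M, far below the free monomer. The first step makes one living end from each initiator, the second hands the living end back, and the third leaves it alone, so [living end] + [initiator] stays at that charge. We therefore freeze [living end] at the charge once the start is over, and set up this small table: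

birch, 65 °C: first-step constant 6.28 /M/s; second-step constant 284 /M/s; lag 1.85 s; clock 14.2 s

elm, 50 °C: first-step constant 2.75 /M/s; second-step constant 142 /M/s; lag 4.23 s; clock 28.4 s

The chain clock is ln(2) over the second-step constant times the charge of initiator: the half-life of free monomer with [living end] frozen at the full charge, a pseudo-first-order half-life.

The lag is one over the first-step constant times the charge of free monomer. [Living end] climbs with that time constant, so in this reckoning birch and elm each run as if the full charge had arrived one lag late. We may hold [free monomer] at its charge during the climb, since the lag is shorter than the clock in birch and in elm.

Reading the clocks against each other, elm's is twice birch's, because birch's second-step constant is twice elm's.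

Reading along the rows, birch has 18.1 s of running time, more than its clock, so by this reckoning less than 0.5 of its free monomer stays. Elm has 15.8 s, less than its clock, so by this reckoning more than 0.5 stays.

Free monomer left is one half raised to running time over clock. Setting the isomer aside for now, we commit to monomer in chains at 58.8% in birch, and free monomer at 68.0% in elm.

The forecast says monomer in chains at 57.6% for birch and free monomer at 68.3% for elm, and it holds the isomer small on this ground: “Isomerisation needs initiator, which has largely gone before many chains exist”. It names the same winners as our reckoning, and its birch figure makes room for the isomer that ours set aside.

The simulation gives monomer in chains at 57.6% in birch and free monomer at 68.1% in elm. At 20.0 s birch holds 1.72 × 10⁻⁴ M of living end, with 0.0574% of its initiator left. Now take birch with 0.21 M of free monomer at the same loading and time. The charge of initiator becomes 4.20 × 10⁻⁴ M, the lag 0.758 s and the clock 5.81 s, so the clock leaves 10.1% free. That flask holds 10.1% free monomer and 88.8% monomer in chains at 20.0 s.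

(The numbers of this flask were drawn at random within sensible limits; the run is a simulation.)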